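Start from the birch run: it charges the same [J] as the elm run, 240 mM, and more L, 150 mM against 65.0 mM.

| flask | L | J | time |
|---|---|---|---|
| alder | 300 mM | 240 mM |  |
| cedar | 180 mM | 120 mM |  |
| larch | 300 mM | 480 mM |  |
| birch | 150 mM | 240 mM |  |
| elm | 65.0 mM | 240 mM | 45 min |

| run | time / min | [Q] / mM |
|---|---|---|
| alder run | 3.4 | 39 |
| alder run | 10 | 74 |
| alder run | 20 | 98 |
| alder run | 31 | 101 |
| alder run | 45 | 106 |
| cedar run | 3.4 | 15 |
| cedar run | 10 | 25 |
| cedar run | 20 | 41 |
| cedar run | 31 | 45 |
| cedar run | 45 | 53 |
| larch run | 3.4 | 78 |
| larch run | 10 | 126 |
| larch run | 20 | 137 |
| larch run | 31 | 145 |
| larch run | 45 | 143 |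
| birch run | 3.4 | 20 |
| birch run | 10 | 44 |
| birch run | 20 | 53 |
| birch run | 31 | 53 |
| birch run | 45 | 64 |

(each reading ± 3 mM)

1. reaction order in [L] at the outset, round the charge of the alder run, defined at two percent of the L turned into Q (one fixed amount of Q, the same in the runs compared)
2. reaction order in [J] at the outset, round the charge of the alder run, defined at two percent of the L turned into Q
3. Q in the elm run at 45 min, as a share of the L charged
4. which of these the readings show (the product binds the substrate / nothing beyond the main steps / the substrate pairs with itself / the product binds the second partner / the substrate is lost by itself / the second partner pairs with itself)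

- Overall: L + J -> Q.
- Constant volume, constant temperature.
- "The second partner" is J.
- An order is taken over about fifteen percent of the charge, up and down.

The first readings give the orders as a rough reckoning. Halving L from the alder run to the birch run divides the first reading by 1.95, and doubling J from the alder run to the larch run multiplies it by 2.00, so each order reads near one.

The birch curve then draws itself. It opens at 20 mM by 3.4 min, and its readings from 20 min onward average 56.7 mM. That level lies far below the L charged, so the readings suggest that L leaves by some other way as well. The level share, the part of the L charged that ends as Q while [J] stays near this charge, reads 37.8% in the birch run. Taking [J] as steady, the curve bends like a pseudo-first-order one, and the first reading then gives a time constant of 7.81 min.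

Scaled to the L of the elm run, the curve climbs at about 2.55 mM min⁻¹ over the first minutes, bends near 7.81 min, and runs toward 24.6 mM. The asked time is 5.76 time constants, so the elm run should stand on its level by then. Its Q takes less J than in the birch run, so this reckoning expects [J] to stay nearer its charge in the elm run and a share somewhat above 37.8%.

The forecast sets the orders at 1 in L and 1 in J, puts the elm run higher than the level share of the birch run, at 42%, and answers that the substrate is lost by itself, with the ground: “More J raises the plateau share”.

The flask gives orders of 1.0 in L and 1.1 in J and 43.1% in the elm run, and the answer is that the substrate is lost by itself.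

    L + J → Q (0.2358 M⁻¹ min⁻¹)
    L + J → X (0.1320 M⁻¹ min⁻¹)
    L → Ju (0.03840 min⁻¹)

The elm run stands 5.3 percentage points above the level share of 37.8% read from the birch run. Part of its L goes to X alongside Q, and part goes to Ju without J taking any part. Taking the loss to Ju away lifts Q in the elm run at 45 min from 43.1% to 61.5%, a gain of 18 points, which is 32% of what is missing.

The readings are calculated with made-up constants.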